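## The problem

The target is a (2S)-flavanone in which ring A is a 5,7-dihydroxy arene carrying a prenyl group at C8, ring C is the dihydropyranone, and ring B (2′-methoxy, 4′-hydroxy, 5′-(1,1-dimethylallyl)) hangs from C2. C2 is the only stereocentre, so nothing in the molecule can relay chirality to it and a chiral catalyst has to set it. It is also fragile: it is benzylic, bound to O1 and β to the C4 ketone, so base can open ring C to the 2′-hydroxychalcone and scramble it. Ring A poses a regiochemical question (prenyl at C8, not C6), and ring B needs a quaternary benzylic carbon ortho to a phenol and para to a methoxy group. The two alkenes rule out hydrogenolysis and strong acid: the trisubstituted prenyl alkene can cyclise onto the 7-hydroxyl, and the vinyl group onto the 4′-hydroxyl. The feature that opens the molecule is that C2 is joined to ring B by the single C2–C1′ bond and is the β-carbon of the C4 ketone. Ring C can therefore start as a flat chromone whose C2 is the only electrophilic carbon and accepts the whole of ring B as an aryl nucleophile under catalyst control.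

## Retrosynthesis

**Target 16 to tris-MOM ether 15.** Three O–CH2OCH3 bonds are cut. Benzyl ethers would need hydrogenolysis, which the alkenes forbid; silyl ethers are at risk in aqueous KOH or need basic fluoride; methyl ethers need boron halides. MOM ethers withstand n-BuLi, hot amine and aqueous KOH, and leave in dilute acid, after which no base touches the free flavanone. The forward step must unmask three phenols without protonating either alkene.

**15 to chromone 6 and boronic acid 14.** The C2–C1′ bond is cut. The neighbouring cut, O1–C2 (oxa-Michael closure of a chalcone), is reversible and has no dependable enantioselective version for an unactivated chalcone. The chosen cut makes the stereocentre in the same event as the only skeletal bond, and gives two achiral halves of similar size. The forward reaction must transfer an ortho-substituted aryl group to an electron-rich chromone. This points to rhodium with a chiral diene, since palladium/pyridine-oxazoline systems are generally less tolerant of ortho substituents.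

**6 to acetophenone 4 (through enaminone 5).** O1–C2 and C2–C3 are cut; C2 comes from an amide acetal. A formate Claisen condensation would reach the same ring but ends in a separate dehydration, whereas the enaminone closes and eliminates in one operation. The precursor is a simple ortho-hydroxyacetophenone. The forward step must close the pyranone without strong acid, because two MOM ethers are already in place.

**4 to 3, and 3 to phloroacetophenone 1 and prenyl bromide 2.** Two O–MOM bonds and the aryl–CH2 bond of the prenyl group are cut. Because C3 and C5 of 1 are equivalent, mono-C-prenylation can give only one isomer. The C8/C6 question then reduces to which ortho-hydroxyl of 3 stays free. The hydroxyl wedged between prenyl and acetyl is the hindered, chelated one; it stays free and later becomes O1, which places the prenyl at C8.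

**14 to aryl bromide 11 (through 12 and 13).** The C–B bond is traced to a C–Br bond by lithiation–borylation. A palladium-catalysed borylation would add a second metal and heat, whereas bromine–lithium exchange at −78 °C is faster than any deprotonation and leaves the MOM ether and the vinyl group alone. The bromine of 7 already sits on the carbon that becomes C1′.

**11 to phenol 10, 10 to prenyl ether 8 (through dienone 9), 8 to bromophenol 7 and 2.** The O–MOM bond, the aryl–C(quaternary) bond and the O–prenyl bond are cut. Direct Friedel–Crafts prenylation would give the linear prenyl isomer. An aromatic Claisen rearrangement inverts the allyl unit and gives the 1,1-dimethylallyl group. Bromine blocks the para position, and the methoxy group steers migration to the remote ortho carbon.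

## Roads not taken

**Alternative 1: oxocarbenium–styrene cycloaddition.** The cut is O1–C2 plus C3–C4. Trimethyl orthoformate and a chiral confined Brønsted acid would turn salicylaldehyde A1 into its O-methyl oxocarbenium ion (an ortho-quinone methide equivalent). This would add styrene A2 and close ring C as the 2,4-cis (2S)-4-methoxyflavan A3.
- Merits: two bonds and a ring form in one convergent, catalyst-controlled step from two arenes. No chromone and no boron reagent are needed. In ring-forming power this road is better than the chosen plan, whose key step makes one bond.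
- Weak points: A2 is a very electron-rich styrene and prone to cationic oligomerisation. The prenyl alkene of A1 and the vinyl group of A2 are competing nucleophiles for the cation. Three MOM acetals must survive a very strong acid in the presence of an orthoformate. A3 is at the wrong oxidation level at C4, so the methyl ether must be exchanged and oxidised to the ketone in at least two more steps, and the C4 centre is discarded.
- Comparison: the chosen plan offers a single electrophilic site, no carbocation near either alkene, the correct oxidation level directly from the key step, and a closer known reaction type.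

**Alternative 2: biomimetic Claisen cyclisation, ring A last.** The cut is C4a–C5. With Mg(OCH3)2 the extended enolate of dihydropyranone keto ester A4 would attack its terminal ester through C4a. Ring A would close and aromatise to the 5,7-dihydroxy arene A5.
- Merits: the ring A phenols appear unprotected, so only one MOM remains. The prenyl position is fixed by chain connectivity, not by arene selectivity. In protecting-group economy this road is better.
- Weak points: A4 is far more complex than 6 or 14. It needs its own asymmetric entry to the C2 centre and a prenyl-branched polycarbonyl chain. The C2–O1 bond of A4 is β to the ring ketone, so the basic alkoxide can open the ring by elimination and racemise C2 before ring A forms. The chain also has other cyclisation modes (O-acylation, aldol at the ring ketone).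
- Comparison: the chosen plan solves the same regiochemical problem by the symmetry of 1 in three steps. It creates the stereocentre late under nearly neutral conditions.

**Alternative 3: Claisen–Cope relay of prenyl from O5 to C8.** The cut is the C8–CH2 bond. Eu(fod)3, tris(6,6,7,7,8,8,8-heptafluoro-2,2-dimethyloctane-3,5-dionato)europium (trivalent europium), chelated between the C4 carbonyl and O5 of the 5-O-prenyl flavanone A6, would trigger Claisen rearrangement to C6 and Cope rearrangement on to C8. The product is diacetate A7.
- Merits: this prenyl transfer is well established on flavanones, mild and regiospecific by mechanism. For the prenyl installation alone its precedent is stronger than that of any step in the chosen plan. It would be the natural rescue if 6 proved inert to arylation.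
- Weak points: it does not address C2, so A6 must first be made as a single enantiomer by another asymmetric step. Three phenols must be differentiated (acetates at O7 and O4′, prenyl on the chelated 5-hydroxyl). The relay can stall after the first shift, with the inverted allyl unit left at C6, if enolisation outpaces the Cope step. A Lewis acid with heat, and later basic acetate removal, act on a formed and epimerisable (S)-flavanone.
- Comparison: the chosen plan installs the prenyl in step 1 on a symmetric arene. It makes the stereocentre and the skeletal bond together, and leaves only one mild step after the stereocentre exists.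

Key step: step 8

Assumption 1: transposing the facial model for cyclohexenone to the chromone, the (S,S)-diene is taken as the enantiomer that gives (2S); the antipodal ligand is equally available should the sense prove opposite.

Assumption 2: 4-bromo-3-methoxyphenol and both enantiomers of the diene ligand are taken as purchasable.

## Route

Step 1
Reactants: 1 2,4,6-trihydroxyacetophenone (dried); 2 prenyl bromide (1-bromo-3-methylbut-2-ene)
Product: 3 1-[2,4,6-trihydroxy-3-(3-methylbut-2-en-1-yl)phenyl]ethan-1-one
Conditions: 2 (1.0 equiv), DBU (1.1 equiv), THF, 0 °C → rt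
Reagents that add atoms: none
Why: Base-mediated C-prenylation of an acylphloroglucinol, whose ambident anion reacts at ring carbon; C3 and C5 of 1 are equivalent, so only one mono-C-prenyl isomer can form. Keeping 2 limiting holds back bis-prenylation and O-alkylation, which are removed by chromatography.

Step 2
Reactants: 3 1-[2,4,6-trihydroxy-3-(3-methylbut-2-en-1-yl)phenyl]ethan-1-one
Product: 4 1-[2-hydroxy-4,6-bis(methoxymethoxy)-3-(3-methylbut-2-en-1-yl)phenyl]ethan-1-one
Conditions: MOMCl (2.2 equiv), iPr2NEt (3 equiv), CH2Cl2, 0 °C → rt
Reagents that add atoms: chloromethyl methyl ether (MOMCl), COCCl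
Why: Williamson-type O-alkylation of phenoxides: the unchelated 4-hydroxyl reacts first, then the ortho-hydroxyl flanked by hydrogen, while the one wedged between prenyl and acetyl stays as the hydrogen-bonded phenol. This leaves free the oxygen that becomes O1 next to the prenyl-bearing carbon. An HMBC correlation from the chelated hydroxyl proton to the prenyl-bearing carbon and an NOE from the lone aromatic proton to both OCH2O groups would verify the regiochemistry of 4 before it is carried forward.

Step 3
Reactants: 4 1-[2-hydroxy-4,6-bis(methoxymethoxy)-3-(3-methylbut-2-en-1-yl)phenyl]ethan-1-one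
Product: 6 5,7-bis(methoxymethoxy)-8-(3-methylbut-2-en-1-yl)-4H-chromen-4-one, via enaminone 5 (not isolated)
Conditions: Me2NCH(OMe)2 (3 equiv), toluene, 95 °C; evaporate; then p-TsOH·H2O (1.0 equiv), CH2Cl2, 0 °C → rt
Reagents that add atoms: N,N-dimethylformamide dimethyl acetal, COC(OC)N(C)C
Why: Enaminone route to chromones: condensation of the methyl ketone with the amide acetal gives 5, whose protonated form is attacked by the chelated phenol at the β-carbon and then loses dimethylamine. The amine set free consumes the single equivalent of acid, so the medium never becomes strongly acidic and the aryl MOM ethers should survive, as they do in the related iodine-induced cyclisations of such enaminones.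

Step 4
Reactants: 7 4-bromo-3-methoxyphenol; 2 prenyl bromide
Product: 8 1-bromo-2-methoxy-4-[(3-methylbut-2-en-1-yl)oxy]benzene
Conditions: 2 (1.2 equiv), K2CO3, acetone, reflux
Reagents that add atoms: none
Why: Williamson ether synthesis of a simple phenol with a primary allylic bromide; substitution at the unsubstituted terminus gives the linear prenyl ether.

Step 5
Reactants: 8 1-bromo-2-methoxy-4-[(3-methylbut-2-en-1-yl)oxy]benzene
Product: 10 4-bromo-5-methoxy-2-(2-methylbut-3-en-2-yl)phenol, via ortho-dienone 9 (not isolated)
Conditions: PhNEt2, 190 °C, sealed vessel, argon, stopped as soon as 8 is consumed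
Reagents that add atoms: none
Why: Aromatic Claisen rearrangement: the [3,3] shift inverts the allyl unit, placing the 1,1-dimethylallyl group on an ortho carbon, and tautomerisation of 9 restores the arene. Bromine blocks the para position, and the ortho carbon between the ether oxygen and the methoxy group is disfavoured sterically for a quaternary centre and electronically, since a meta donor directs migration to the remote ortho carbon. The amine solvent buffers the phenol and the short heating time limits the abnormal Claisen pathway.

Step 6
Reactants: 10 4-bromo-5-methoxy-2-(2-methylbut-3-en-2-yl)phenol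
Product: 11 1-bromo-2-methoxy-4-(methoxymethoxy)-5-(2-methylbut-3-en-2-yl)benzene
Conditions: NaH, THF, 0 °C; MOMCl, 0 °C → rt
Reagents that add atoms: chloromethyl methyl ether (MOMCl), COCCl
Why: O-alkylation of the sodium phenoxide; NaH is used because the hydroxyl is hindered by the adjacent quaternary carbon. The MOM ether is needed to withstand n-BuLi and aqueous KOH.

Step 7
Reactants: 11 1-bromo-2-methoxy-4-(methoxymethoxy)-5-(2-methylbut-3-en-2-yl)benzene
Product: 14 [2-methoxy-4-(methoxymethoxy)-5-(2-methylbut-3-en-2-yl)phenyl]boronic acid, via aryllithium 12 (not isolated), via lithium aryltriisopropoxyborate 13 (not isolated)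
Conditions: n-BuLi (1.05 equiv), THF, −78 °C; B(OiPr)3 (1.5 equiv), −78 → 0 °C; then 1 M HCl to pH 6, 0 °C; used promptly
Reagents that add atoms: triisopropyl borate, CC(C)OB(OC(C)C)OC(C)C; water, O
Why: Lithiation–borylation: bromine–lithium exchange at −78 °C outruns any deprotonation and gives 12, stabilised by the ortho-methoxy group. Trapping with the borate ester gives ate complex 13, and hydrolysis at pH 6 releases the boronic acid without touching the MOM ether.

Step 8
Reactants: 6 5,7-bis(methoxymethoxy)-8-(3-methylbut-2-en-1-yl)-4H-chromen-4-one; 14 [2-methoxy-4-(methoxymethoxy)-5-(2-methylbut-3-en-2-yl)phenyl]boronic acid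
Product: 15 (2S)-2-[2-methoxy-4-(methoxymethoxy)-5-(2-methylbut-3-en-2-yl)phenyl]-5,7-bis(methoxymethoxy)-8-(3-methylbut-2-en-1-yl)-2,3-dihydro-4H-chromen-4-one
Conditions: [RhCl(C2H4)2]2 (2.5 mol %, monovalent rhodium), (1S,4S)-2,5-diphenylbicyclo[2.2.2]octa-2,5-diene (5.5 mol %), 14 (2.5 equiv), aq. KOH (0.5 equiv), toluene–H2O, 40 °C
Reagents that add atoms: none
Why: KOH converts the chloride precatalyst into a diene–Rh–OH species (monovalent rhodium) that takes the aryl group from 14 by transmetalation; the aryl–rhodium complex binds and inserts the C2=C3 bond of 6, delivering the aryl to C2, and water protonates the oxa-π-allyl rhodium enolate at C3, releasing 15 and regenerating Rh–OH. The closest known reaction type is the rhodium/chiral-diene-catalysed asymmetric 1,4-addition of arylboronic acids to chromones (Hayashi–Miyaura conjugate arylation), which gives 2-arylchroman-4-ones. No ring closes; the C2–C1′ bond and the C2 stereocentre form together. The stereocentre is controlled by the C2-symmetric diene alone: its phenyl groups block one quadrant, so the chromone coordinates with its carbonyl turned away from them and exposes one enantioface, and by transposing the cyclohexenone model the (S,S)-ligand should give (2S). Regioselectivity is inherent, because C2 is the only β-carbon of the cyclic β-alkoxy enone. Chemoselectivity rests on the inertness of the unactivated prenyl and vinyl alkenes toward aryl–rhodium insertion, and 1,2-addition to the product ketone is disfavoured by the flanking 5-O-MOM group. The main competition is protodeboronation of the ortho-methoxy boronic acid, countered by an excess of 14, substoichiometric base and moderate temperature. C2 should keep its configuration because the base is substoichiometric and held in the aqueous phase, which keeps enolisation at C3 and ring opening to the chalcone slow.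

Step 9
Reactants: 15 (2S)-2-[2-methoxy-4-(methoxymethoxy)-5-(2-methylbut-3-en-2-yl)phenyl]-5,7-bis(methoxymethoxy)-8-(3-methylbut-2-en-1-yl)-2,3-dihydro-4H-chromen-4-one
Product: 16 (2S)-5,7-dihydroxy-2-[4-hydroxy-2-methoxy-5-(2-methylbut-3-en-2-yl)phenyl]-8-(3-methylbut-2-en-1-yl)-2,3-dihydro-4H-chromen-4-one (CNP0308136.1)
Conditions: 3 M aq. HCl, MeOH, 45 °C, stopped when the last MOM group has left
Reagents that add atoms: none
Why: Acid-catalysed acetal exchange of the three aryl MOM ethers with methanol, the usual unmasking of prenylated flavonoids. The acid is dilute and the temperature low so that neither alkene is protonated, and C2 is untouched because no base is present.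

## Compound list

1 | 2,4,6-trihydroxyacetophenone | CC(=O)c1c(O)cc(O)cc1O | starting material
2 | prenyl bromide (1-bromo-3-methylbut-2-ene) | CC(C)=CCBr | starting material
3 | 1-[2,4,6-trihydroxy-3-(3-methylbut-2-en-1-yl)phenyl]ethan-1-one | CC(=O)c1c(O)cc(O)c(CC=C(C)C)c1O | intermediate
4 | 1-[2-hydroxy-4,6-bis(methoxymethoxy)-3-(3-methylbut-2-en-1-yl)phenyl]ethan-1-one | CC(=O)c1c(O)c(CC=C(C)C)c(OCOC)cc1OCOC | intermediate
5 | (E)-3-(dimethylamino)-1-[2-hydroxy-4,6-bis(methoxymethoxy)-3-(3-methylbut-2-en-1-yl)phenyl]prop-2-en-1-one | CN(C)/C=C/C(=O)c1c(O)c(CC=C(C)C)c(OCOC)cc1OCOC | intermediate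
6 | 5,7-bis(methoxymethoxy)-8-(3-methylbut-2-en-1-yl)-4H-chromen-4-one | O=c1ccoc2c(CC=C(C)C)c(OCOC)cc(OCOC)c12 | intermediate
7 | 4-bromo-3-methoxyphenol | COc1cc(O)ccc1Br | starting material
8 | 1-bromo-2-methoxy-4-[(3-methylbut-2-en-1-yl)oxy]benzene | COc1cc(OCC=C(C)C)ccc1Br | intermediate
9 | 4-bromo-3-methoxy-6-(2-methylbut-3-en-2-yl)cyclohexa-2,4-dien-1-one (racemic) | O=C1C=C(OC)C(Br)=CC1C(C)(C)C=C | intermediate
10 | 4-bromo-5-methoxy-2-(2-methylbut-3-en-2-yl)phenol | C=CC(C)(C)c1cc(Br)c(OC)cc1O | intermediate
11 | 1-bromo-2-methoxy-4-(methoxymethoxy)-5-(2-methylbut-3-en-2-yl)benzene | C=CC(C)(C)c1cc(Br)c(OC)cc1OCOC | intermediate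
12 | [2-methoxy-4-(methoxymethoxy)-5-(2-methylbut-3-en-2-yl)phenyl]lithium | C=CC(C)(C)c1cc([Li])c(OC)cc1OCOC | intermediate
13 | lithium [2-methoxy-4-(methoxymethoxy)-5-(2-methylbut-3-en-2-yl)phenyl]tri(propan-2-yloxy)borate | [Li+].C=CC(C)(C)c1cc([B-](OC(C)C)(OC(C)C)OC(C)C)c(OC)cc1OCOC | intermediate
14 | [2-methoxy-4-(methoxymethoxy)-5-(2-methylbut-3-en-2-yl)phenyl]boronic acid | C=CC(C)(C)c1cc(B(O)O)c(OC)cc1OCOC | intermediate
15 | (2S)-2-[2-methoxy-4-(methoxymethoxy)-5-(2-methylbut-3-en-2-yl)phenyl]-5,7-bis(methoxymethoxy)-8-(3-methylbut-2-en-1-yl)-2,3-dihydro-4H-chromen-4-one | C=CC(C)(C)c1cc([C@@H]2CC(=O)c3c(OCOC)cc(OCOC)c(CC=C(C)C)c3O2)c(OC)cc1OCOC | intermediate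
16 | (2S)-5,7-dihydroxy-2-[4-hydroxy-2-methoxy-5-(2-methylbut-3-en-2-yl)phenyl]-8-(3-methylbut-2-en-1-yl)-2,3-dihydro-4H-chromen-4-one (CNP0308136.1) | C=CC(C)(C)c1cc([C@@H]2CC(=O)c3c(O)cc(O)c(CC=C(C)C)c3O2)c(OC)cc1O | target

## Step count and least certain steps

Total: 9 steps. Longest linear sequence: 6 steps (7 to 16 through steps 4, 5, 6, 7, 8 and 9). The ring A branch (steps 1 to 3) is three steps and joins at step 8.

**Step 8 (key step).**
- What may go wrong: protodeboronation of the electron-rich, ortho-substituted boronic acid may outrun aryl transfer, because the 5,7-dialkoxy pattern donates into the pyranone and makes 6 a weak acceptor. Facial selectivity may be poor if the 5-O-MOM and 8-prenyl groups disturb binding. The enantiomeric purity may erode by base-induced ring opening and reclosure.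
- Fallback: it sets out from 11 and 4 and returns at 15. Bromine–lithium exchange of 11 (n-BuLi, THF, −78 °C) and quenching with N,N-dimethylformamide would give 2-methoxy-4-(methoxymethoxy)-5-(2-methylbut-3-en-2-yl)benzaldehyde F1. Claisen–Schmidt condensation of F1 with 4 (KOH, EtOH) would give the 2′-hydroxychalcone F2. NaOAc in refluxing ethanol would close ring C through the only free phenol and give the racemic tris-MOM flavanone F3. Preparative chromatography on a chiral stationary phase would deliver 15.

**Step 5.**
- What may go wrong: thermal fragmentation of the prenyl ether back to the phenol, and onward reaction of the product at 190 °C (abnormal Claisen rearrangement, or cyclisation of the phenol onto the vinyl group).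
- Fallback: it sets out from 8 and returns at 10. The rearrangement would be run in PhNEt2 with Ac2O and NaOAc, so that the phenol is captured as it forms as 4-bromo-5-methoxy-2-(2-methylbut-3-en-2-yl)phenyl acetate F4, which cannot rearrange or cyclise further. Methanolysis (K2CO3, MeOH, rt) would then give 10.

**Step 3.**
- What may go wrong: loss of the MOM group peri to the carbonyl during the acid-induced cyclisation, or incomplete closure if the acid is held too weak.
- Fallback: it sets out from 4 and returns at 6 with no acid at any point. Claisen condensation of 4 with ethyl formate (NaH, THF) and neutral work-up would give the cyclic hemiacetal 2-hydroxy-5,7-bis(methoxymethoxy)-8-(3-methylbut-2-en-1-yl)-2,3-dihydro-4H-chromen-4-one F5. Sulfonylation and elimination (MsCl, Et3N, CH2Cl2, 0 °C) would then give 6.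

**Step 9.**
- What may go wrong: acid-induced addition of the 7-hydroxyl to the prenyl alkene, or of the 4′-hydroxyl to the vinyl group, before the last MOM group has left.
- Fallback: it sets out from 15 and returns at 16 without protic acid. Me3SiOTf and 2,2′-bipyridyl (CH2Cl2, 0 °C) would exchange the aryl MOM ethers for silyl ethers, giving the tris(trimethylsilyl) ether F6. Addition of water would hydrolyse F6 to 16.

**Step 7.**
- What may go wrong: protodeboronation and boroxine formation during isolation and storage of the electron-rich boronic acid, which makes its stoichiometry in step 8 uncertain.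
- Fallback: it sets out from 11 and returns at 15. Aryllithium 12 would be quenched with 2-isopropoxy-4,4,5,5-tetramethyl-1,3,2-dioxaborolane to give the chromatographable pinacol boronate F7. F7 would be used in place of 14 under the conditions of step 8, where aqueous KOH activates it in the flask.

## Further compounds

F1 | step 8 | 2-methoxy-4-(methoxymethoxy)-5-(2-methylbut-3-en-2-yl)benzaldehyde | C=CC(C)(C)c1cc(C=O)c(OC)cc1OCOC
F2 | step 8 | (E)-1-[2-hydroxy-4,6-bis(methoxymethoxy)-3-(3-methylbut-2-en-1-yl)phenyl]-3-[2-methoxy-4-(methoxymethoxy)-5-(2-methylbut-3-en-2-yl)phenyl]prop-2-en-1-one | C=CC(C)(C)c1cc(/C=C/C(=O)c2c(O)c(CC=C(C)C)c(OCOC)cc2OCOC)c(OC)cc1OCOC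
F3 | step 8 | racemic 2-[2-methoxy-4-(methoxymethoxy)-5-(2-methylbut-3-en-2-yl)phenyl]-5,7-bis(methoxymethoxy)-8-(3-methylbut-2-en-1-yl)-2,3-dihydro-4H-chromen-4-one | C=CC(C)(C)c1cc(C2CC(=O)c3c(OCOC)cc(OCOC)c(CC=C(C)C)c3O2)c(OC)cc1OCOC
F4 | step 5 | 4-bromo-5-methoxy-2-(2-methylbut-3-en-2-yl)phenyl acetate | C=CC(C)(C)c1cc(Br)c(OC)cc1OC(C)=O
F5 | step 3 | 2-hydroxy-5,7-bis(methoxymethoxy)-8-(3-methylbut-2-en-1-yl)-2,3-dihydro-4H-chromen-4-one (racemic) | O=C1CC(O)Oc2c(CC=C(C)C)c(OCOC)cc(OCOC)c12
F6 | step 9 | (2S)-2-[2-methoxy-5-(2-methylbut-3-en-2-yl)-4-(trimethylsilyloxy)phenyl]-8-(3-methylbut-2-en-1-yl)-5,7-bis(trimethylsilyloxy)-2,3-dihydro-4H-chromen-4-one | C=CC(C)(C)c1cc([C@@H]2CC(=O)c3c(O[Si](C)(C)C)cc(O[Si](C)(C)C)c(CC=C(C)C)c3O2)c(OC)cc1O[Si](C)(C)C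
F7 | step 7 | 2-[2-methoxy-4-(methoxymethoxy)-5-(2-methylbut-3-en-2-yl)phenyl]-4,4,5,5-tetramethyl-1,3,2-dioxaborolane | C=CC(C)(C)c1cc(B2OC(C)(C)C(C)(C)O2)c(OC)cc1OCOC
A1 | alternative 1 | 2-hydroxy-4,6-bis(methoxymethoxy)-3-(3-methylbut-2-en-1-yl)benzaldehyde | O=Cc1c(O)c(CC=C(C)C)c(OCOC)cc1OCOC
A2 | alternative 1 | 1-ethenyl-2-methoxy-4-(methoxymethoxy)-5-(2-methylbut-3-en-2-yl)benzene | C=CC(C)(C)c1cc(C=C)c(OC)cc1OCOC
A3 | alternative 1 | (2S,4S)-4-methoxy-2-[2-methoxy-4-(methoxymethoxy)-5-(2-methylbut-3-en-2-yl)phenyl]-5,7-bis(methoxymethoxy)-8-(3-methylbut-2-en-1-yl)chromane (2,4-cis) | C=CC(C)(C)c1cc([C@@H]2C[C@H](OC)c3c(OCOC)cc(OCOC)c(CC=C(C)C)c3O2)c(OC)cc1OCOC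
A4 | alternative 2 | methyl 4-{(2S)-2-[2-methoxy-4-(methoxymethoxy)-5-(2-methylbut-3-en-2-yl)phenyl]-4-oxo-3,4-dihydro-2H-pyran-6-yl}-7-methyl-3-oxooct-6-enoate | C=CC(C)(C)c1cc([C@@H]2CC(=O)C=C(C(CC=C(C)C)C(=O)CC(=O)OC)O2)c(OC)cc1OCOC
A5 | alternative 2 | (2S)-5,7-dihydroxy-2-[2-methoxy-4-(methoxymethoxy)-5-(2-methylbut-3-en-2-yl)phenyl]-8-(3-methylbut-2-en-1-yl)-2,3-dihydro-4H-chromen-4-one | C=CC(C)(C)c1cc([C@@H]2CC(=O)c3c(O)cc(O)c(CC=C(C)C)c3O2)c(OC)cc1OCOC
A6 | alternative 3 | (2S)-2-[4-acetoxy-2-methoxy-5-(2-methylbut-3-en-2-yl)phenyl]-5-[(3-methylbut-2-en-1-yl)oxy]-4-oxo-3,4-dihydro-2H-chromen-7-yl acetate | C=CC(C)(C)c1cc([C@@H]2CC(=O)c3c(OCC=C(C)C)cc(OC(C)=O)cc3O2)c(OC)cc1OC(C)=O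
A7 | alternative 3 | (2S)-2-[4-acetoxy-2-methoxy-5-(2-methylbut-3-en-2-yl)phenyl]-5-hydroxy-8-(3-methylbut-2-en-1-yl)-4-oxo-3,4-dihydro-2H-chromen-7-yl acetate | C=CC(C)(C)c1cc([C@@H]2CC(=O)c3c(O)cc(OC(C)=O)c(CC=C(C)C)c3O2)c(OC)cc1OC(C)=O
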